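**Retrosynthetic overview**
- Last disconnection: the 5-OH of agecorynin F comes from chelation-controlled cleavage of the 5-O-methyl group of the heptamethyl ether.
- Key disconnection: the C2–C1' bond between the pyranone ring and ring B. C2 of 5,6,7-trimethoxychromone, normally an electrophilic carbon, is made the nucleophile (a C2–zinc species, i.e. an alpha-metalated enol ether that acts as a masked aroyl anion and beta-acylvinyl anion) and is joined to the electrophilic carbon of a ring B aryl iodide.
- The chromone comes from 2'-hydroxy-4',5',6'-trimethoxyacetophenone plus one carbon from DMF-DMA; the iodide comes from 1,2,3,4-tetramethoxybenzene.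
- Ring order: rings A and B are bought as benzenes; the pyranone ring (ring C) is the only ring formed, and it is closed before the key coupling.

Assumption: the target is achiral (no stereocentre), so "single enantiomer" is read as the constitution shown; both benzene starting materials are taken as catalogue compounds.

**Step 1**
Reactants: 1 2'-hydroxy-4',5',6'-trimethoxyacetophenone
Product: 3 5,6,7-trimethoxy-4H-chromen-4-one, via enaminone 2 (not isolated)
Conditions: DMF-DMA (2 equiv), toluene, 100 °C; evaporate; then conc. HCl, CH2Cl2, 40 °C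
Reagents that add atoms: N,N-dimethylformamide dimethyl acetal, COC(OC)N(C)C
Why: Enaminone chromone synthesis: the methyl ketone condenses with the amide acetal to the (E)-enaminone, and acid then triggers intramolecular oxa-Michael addition of the ortho phenol and loss of dimethylamine to close the pyranone ring, the ring A methyl ethers being inert.

**Step 2**
Reactants: 4 1,2,3,4-tetramethoxybenzene
Product: 5 1-iodo-2,3,4,5-tetramethoxybenzene
Conditions: NIS (1.05 equiv), CF3CO2H (10 mol %), MeCN, 0 °C to rt, dark
Reagents that add atoms: N-iodosuccinimide, O=C1CCC(=O)N1I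
Why: Electrophilic aromatic iodination: the two free positions of 4 are equivalent by symmetry and each is ortho and para to a methoxy group, so one equivalent of NIS gives a single monoiodide, and the iodine slows a second substitution.

**Step 3**
Reactants: 3 5,6,7-trimethoxy-4H-chromen-4-one; 5 1-iodo-2,3,4,5-tetramethoxybenzene
Product: 7 5,6,7-trimethoxy-2-(2,3,4,5-tetramethoxyphenyl)-4H-chromen-4-one, via diorganozinc 6 (not isolated)
Conditions: Zn(TMP)2·2MgCl2·2LiCl (0.6 equiv; TMP = 2,2,6,6-tetramethylpiperidin-1-yl), THF, −30 °C, 1 h; then 5 (1.1 equiv), Pd(OAc)2 (2 mol %), SPhos (4 mol %), THF, −30 to 40 °C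
Reagents that add atoms: none
Why: Knochel-type C–H zincation followed by Negishi cross-coupling: MgCl2 and LiCl bind the C4 carbonyl (chelated with the 5-methoxy group), which acidifies the C2–H next to the ring oxygen and keeps the amide away from C3, so the zinc amide metalates C2 to give 6, whose normally electrophilic C2 now reacts as a carbanion and is joined under palladium catalysis to the electrophilic carbon of iodide 5, the covalent C–Zn bond tolerating the ketone and the ethers.

**Step 4**
Reactants: 7 5,6,7-trimethoxy-2-(2,3,4,5-tetramethoxyphenyl)-4H-chromen-4-one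
Product: 9 agecorynin F (5-hydroxy-6,7-dimethoxy-2-(2,3,4,5-tetramethoxyphenyl)-4H-chromen-4-one), via boron chelate 8 (not isolated)
Conditions: BCl3 (1.5 equiv), CH2Cl2, −20 to 0 °C; then H2O
Reagents that add atoms: none
Why: Chelation-controlled Lewis acid ether cleavage: BCl3 is held between the C4 carbonyl and the peri 5-methoxy oxygen in a six-membered chelate, so chloride removes only that methyl group at 0 °C, and hydrolysis of 8 frees the hydrogen-bonded 5-hydroxyl while the six other methoxy groups stay.

**Compound list**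
1 | 1-(2-hydroxy-4,5,6-trimethoxyphenyl)ethan-1-one (2'-hydroxy-4',5',6'-trimethoxyacetophenone) | CC(=O)c1c(O)cc(OC)c(OC)c1OC | starting material
2 | (E)-3-(dimethylamino)-1-(2-hydroxy-4,5,6-trimethoxyphenyl)prop-2-en-1-one (enaminone, not isolated) | CN(C)/C=C/C(=O)c1c(O)cc(OC)c(OC)c1OC | intermediate
3 | 5,6,7-trimethoxy-4H-chromen-4-one | COc1cc2occc(=O)c2c(OC)c1OC | intermediate
4 | 1,2,3,4-tetramethoxybenzene | COc1ccc(OC)c(OC)c1OC | starting material
5 | 1-iodo-2,3,4,5-tetramethoxybenzene | COc1cc(I)c(OC)c(OC)c1OC | intermediate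
6 | bis(5,6,7-trimethoxy-4-oxo-4H-chromen-2-yl)zinc (zinc on C2 of both chromones; MgCl2/LiCl complex, not isolated) | COc1cc2oc([Zn]c3cc(=O)c4c(OC)c(OC)c(OC)cc4o3)cc(=O)c2c(OC)c1OC | intermediate
7 | 5,6,7-trimethoxy-2-(2,3,4,5-tetramethoxyphenyl)-4H-chromen-4-one | COc1cc(-c2cc(=O)c3c(OC)c(OC)c(OC)cc3o2)c(OC)c(OC)c1OC | intermediate
8 | 5-[(dichloroboranyl)oxy]-6,7-dimethoxy-2-(2,3,4,5-tetramethoxyphenyl)-4H-chromen-4-one (boron on O5, chelated by the C4 carbonyl; not isolated) | COc1cc(-c2cc(=O)c3c(OB(Cl)Cl)c(OC)c(OC)cc3o2)c(OC)c(OC)c1OC | intermediate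
9 | agecorynin F, 5-hydroxy-6,7-dimethoxy-2-(2,3,4,5-tetramethoxyphenyl)-4H-chromen-4-one (achiral) | COc1cc(-c2cc(=O)c3c(O)c(OC)c(OC)cc3o2)c(OC)c(OC)c1OC | target

**Totals**
Total step count: 4. Longest linear sequence: 3 steps (1 to 3 to 7 to 9); step 2 is a one-step side branch.

**Three steps most likely to fail**

Step 3 (most at risk). The regiochemistry of the zincation (C2 rather than C3, where a C3 metal species can ring-open) rests on the mechanistic argument given and is not verified for this substrate. The ortho-substituted, electron-rich iodide may also couple slowly. The fallback sets out from 1 (with 5 as partner) and comes back at 7. Claisen condensation of 1 with diethyl oxalate (NaOEt, EtOH, reflux) gives ethyl 4-(2-hydroxy-4,5,6-trimethoxyphenyl)-2,4-dioxobutanoate F1. This is cyclised in the same pot (cat. H2SO4, EtOH, reflux) to ethyl 5,6,7-trimethoxy-4-oxo-4H-chromene-2-carboxylate F2. LiOH (THF–H2O, 0 °C) then gives 5,6,7-trimethoxy-4-oxo-4H-chromene-2-carboxylic acid F3. Decarboxylative cross-coupling of F3 with 5 (Pd(P(t-Bu)3)2 5 mol %, n-Bu4NCl, Cs2CO3, DMF, 150 °C) gives 7. The carboxyl group fixes the site of the C2 carbanion equivalent, so the outcome no longer depends on which C–H a base removes; this coupling is itself a proposal by analogy with heteroaryl 2-carboxylic acids.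

Step 4. BCl3 may also attack the crowded 6-methoxy group or the inner methoxy groups of ring B. The fallback sets out from 3 and comes back at 9. The chelation-controlled cleavage is done on 3 (BCl3, CH2Cl2, 0 °C), where no ring B ethers are present, to give 5-hydroxy-6,7-dimethoxy-4H-chromen-4-one F4. Benzylation (BnBr, K2CO3, DMF, 60 °C) gives 5-(benzyloxy)-6,7-dimethoxy-4H-chromen-4-one F5. Zincation as in step 3 gives bis[5-(benzyloxy)-6,7-dimethoxy-4-oxo-4H-chromen-2-yl]zinc F6, and coupling with 5 under the step 3 catalyst gives 5-(benzyloxy)-6,7-dimethoxy-2-(2,3,4,5-tetramethoxyphenyl)-4H-chromen-4-one F7. Hydrogenolysis (H2 1 atm, Pd/C, EtOAc, rt) gives 9; the flavone double bond is not reduced under these conditions.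

Step 2. Over-iodination to the diiodide or oxidative demethylation to a quinone could lower the yield. The fallback sets out from 4 and comes back at 5. Directed ortho-lithiation (n-BuLi, TMEDA, THF, 0 °C) gives (2,3,4,5-tetramethoxyphenyl)lithium F8, which is quenched with I2 at −78 °C to give 5. One lithiation allows only one iodine.

**Further compounds**
F1 | step 3 | ethyl 4-(2-hydroxy-4,5,6-trimethoxyphenyl)-2,4-dioxobutanoate | CCOC(=O)C(=O)CC(=O)c1c(O)cc(OC)c(OC)c1OC
F2 | step 3 | ethyl 5,6,7-trimethoxy-4-oxo-4H-chromene-2-carboxylate | CCOC(=O)c1cc(=O)c2c(OC)c(OC)c(OC)cc2o1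
F3 | step 3 | 5,6,7-trimethoxy-4-oxo-4H-chromene-2-carboxylic acid | OC(=O)c1cc(=O)c2c(OC)c(OC)c(OC)cc2o1
F4 | step 4 | 5-hydroxy-6,7-dimethoxy-4H-chromen-4-one | COc1cc2occc(=O)c2c(O)c1OC
F5 | step 4 | 5-(benzyloxy)-6,7-dimethoxy-4H-chromen-4-one | COc1cc2occc(=O)c2c(OCc3ccccc3)c1OC
F6 | step 4 | bis[5-(benzyloxy)-6,7-dimethoxy-4-oxo-4H-chromen-2-yl]zinc | COc1cc2oc([Zn]c3cc(=O)c4c(OCc5ccccc5)c(OC)c(OC)cc4o3)cc(=O)c2c(OCc6ccccc6)c1OC
F7 | step 4 | 5-(benzyloxy)-6,7-dimethoxy-2-(2,3,4,5-tetramethoxyphenyl)-4H-chromen-4-one | COc1cc(-c2cc(=O)c3c(OCc4ccccc4)c(OC)c(OC)cc3o2)c(OC)c(OC)c1OC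
F8 | step 2 | (2,3,4,5-tetramethoxyphenyl)lithium | [Li]c1cc(OC)c(OC)c(OC)c1OC
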